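Both interflavan bonds, each running from C4 of a ring C to C8 of the next ring A, are cut. Both are formed by one reaction, a nickel/photoredox union of a C4 carbinol carbon with a C8 bromide carbon. The key step exploits C4 of the middle ring C. The adjoining ring A, with donors O1, O5 and O7, stabilises a planar radical there, and the axial gallate on C3 leaves only the β face open. In one operation the top–middle dimer carbinol is joined to the fully galloylated 8-bromo bottom unit, which fixes C8 over C6 and sets the 4β centre. All C2 and C3 centres come from (−)-epicatechin, and only hydrogenolysis follows.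

Key step: step 10

Remark: flavan numbering is used within each unit (top = free C8, bottom = C4 methylene). The C4 carbinols are drawn 4β, as DDQ oxidation should deliver them, but either epimer would serve because this centre is lost at the radical stage. The benzoxazoline C2 of 11 and 14 should be an epimer mixture and is drawn without configuration. Compound 7 serves twice, as the bottom unit (step 10) and as the precursor of the middle unit (step 6).

Step 1
Reactants: 1 (−)-epicatechin, (2R,3R)-flavan-3,5,7,3',4'-pentol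
Product: 2 5,7,3',4'-tetra-O-benzylepicatechin (2R,3R; free 3-OH)
Conditions: BnBr (4.4 equiv), K2CO3, DMF, 0 °C → rt, Ar
Reagents that add atoms: benzyl bromide, BrCc1ccccc1
Why: Williamson etherification in which carbonate deprotonates only the four phenols and not the aliphatic 3-OH, while the mild base and low temperature avoid ring-C opening, so 2R,3R is kept.

Step 2
Reactants: 2 5,7,3',4'-tetra-O-benzylepicatechin
Product: 3 3,5,7,3',4'-penta-O-benzylepicatechin (2R,3R)
Conditions: NaH, BnBr, DMF, 0 °C → rt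
Reagents that add atoms: benzyl bromide, BrCc1ccccc1
Why: Williamson etherification of the one remaining alkoxide; with every phenol capped there is no quinone methide pathway, so C2 and C3 are not touched.

Step 3
Reactants: 3 3,5,7,3',4'-penta-O-benzylepicatechin
Product: 4 3,5,7,3',4'-penta-O-benzyl-4β-hydroxyepicatechin (top unit; 2,3-cis, 3,4-trans)
Conditions: DDQ (1.5–2 equiv), CH2Cl2/H2O, rt
Reagents that add atoms: water, O
Why: DDQ benzylic C–H oxidation, established for benzylated flavan-3-ols, in which hydride loss from C4 gives the ring-A-stabilised cation and water should add anti to the axial 3-OBn to give the 4β-carbinol.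

Step 4
Reactants: 2 5,7,3',4'-tetra-O-benzylepicatechin
Product: 5 8-bromo-5,7,3',4'-tetra-O-benzylepicatechin (2R,3R)
Conditions: NBS (1.0 equiv), CH2Cl2, −78 °C → rt
Reagents that add atoms: N-bromosuccinimide, O=C1CCC(=O)N1Br
Why: Electrophilic aromatic bromination in which C8 is the most nucleophilic position of the benzylated ring A, so one equivalent of NBS at low temperature should spare C6 and ring B; halogenating before any C4 oxidation keeps NBS away from an ionisable carbinol.

Step 5
Reactants: 5 8-bromo-5,7,3',4'-tetra-O-benzylepicatechin; 6 3,4,5-tris(benzyloxy)benzoic acid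
Product: 7 8-bromo-5,7,3',4'-tetra-O-benzylepicatechin 3-O-(3,4,5-tri-O-benzylgallate) (bottom unit; 2R,3R)
Conditions: DCC, DMAP (cat.), CH2Cl2, rt
Reagents that add atoms: none
Why: Steglich esterification acylates the axial 3-OH without breaking the C3–O bond, so the configuration is retained.

Step 6
Reactants: 7 8-bromo-5,7,3',4'-tetra-O-benzylepicatechin 3-O-(3,4,5-tri-O-benzylgallate)
Product: 8 8-bromo-5,7,3',4'-tetra-O-benzyl-4β-hydroxyepicatechin 3-O-(3,4,5-tri-O-benzylgallate) (3,4-trans)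
Conditions: DDQ (2 equiv), CH2Cl2/H2O, rt
Reagents that add atoms: water, O
Why: The same DDQ benzylic C–H oxidation as in step 3, a type known to tolerate an 8-bromine or a 3-O-acyl group separately, with water expected to add on the β face opposite the axial gallate.

Step 7
Reactants: 8 8-bromo-5,7,3',4'-tetra-O-benzyl-4β-hydroxyepicatechin 3-O-(3,4,5-tri-O-benzylgallate)
Product: 9 8-bromo-5,7,3',4'-tetra-O-benzyl-4β-(tert-butyldimethylsilyloxy)epicatechin 3-O-(3,4,5-tri-O-benzylgallate) (middle unit)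
Conditions: TBSCl, imidazole, DMAP (cat.), DMF, rt → 40 °C
Reagents that add atoms: tert-butyldimethylsilyl chloride, CC(C)(C)[Si](C)(C)Cl
Why: Imidazole-promoted silylation is chosen over a silyl triflate so that the ionisable benzylic C4–O bond never meets a Lewis acid, and the trans-diaxial O3/O4 arrangement disfavours gallate migration.

Step 8
Reactants: 4 3,5,7,3',4'-penta-O-benzyl-4β-hydroxyepicatechin; 9 middle unit (8-bromide, 4β-OTBS, 3-O-gallate); 10 5,7-di-tert-butyl-3-phenylbenzoxazolium tetrafluoroborate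
Product: 12 3,5,7,3',4'-penta-O-benzylepicatechin-(4β→8)-[5,7,3',4'-tetra-O-benzyl-4β-(tert-butyldimethylsilyloxy)epicatechin 3-O-(3,4,5-tri-O-benzylgallate)], via top-unit 2-alkoxybenzoxazoline adduct 11 (not isolated)
Conditions: 4 (1.5 equiv), 10, pyridine, MTBE, rt, filtered into 9 (1 equiv), NiBr2(dtbbpy) (10 mol %; dtbbpy = 4,4'-di-tert-butyl-2,2'-bipyridine), [Ir(ppy)2(dtbbpy)]PF6 (2 mol %), quinuclidine, MTBE/DMA, 450 nm LEDs, rt, Ar
Reagents that add atoms: none
Why: Proposed new method: adduct 11 should be oxidised by the excited photocatalyst, deprotonated and cleaved by β-scission to the planar, ring-A-stabilised C4 radical, which is captured by the aryl-nickel species formed when zerovalent nickel inserts into the C8–Br bond of 9, and reductive elimination from trivalent nickel then forges C4–C8 with the axial 3-OBn and the cis C2 aryl group covering the α face so that the new centre forms 4β (3,4-trans); the closest known reaction type is the nickel/photoredox deoxygenative arylation of secondary alcohols through benzoxazolium adducts, not yet shown for a flavan C4 or an aryl bromide flanked by two oxygens.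

Step 9
Reactants: 12 top–middle dimer 4-O-TBS ether
Product: 13 3,5,7,3',4'-penta-O-benzylepicatechin-(4β→8)-[5,7,3',4'-tetra-O-benzyl-4β-hydroxyepicatechin 3-O-(3,4,5-tri-O-benzylgallate)]
Conditions: TBAF, AcOH (1:1), THF, 0 °C → rt
Reagents that add atoms: none
Why: Fluoride desilylation buffered with acetic acid is neither basic enough to cleave or shift the gallate nor acidic enough to ionise the C4–O bond, and it touches no stereocentre.

Step 10
Reactants: 13 top–middle dimer C4 carbinol; 10 5,7-di-tert-butyl-3-phenylbenzoxazolium tetrafluoroborate; 7 bottom unit (8-bromide, 3-O-gallate)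
Product: 15 perbenzylated epicatechin-(4β→8)-epicatechin 3-O-gallate-(4β→8)-epicatechin 3-O-gallate, via dimer 2-alkoxybenzoxazoline adduct 14 (not isolated)
Conditions: 13 (1 equiv), 10, pyridine, MTBE, rt, filtered into 7 (2 equiv), NiBr2(dtbbpy) (15 mol %), [Ir(ppy)2(dtbbpy)]PF6 (2 mol %), quinuclidine, MTBE/DMA, 450 nm LEDs, rt, Ar
Reagents that add atoms: none
Why: Proposed new method: carbinol 13 condenses with 10 to adduct 14, whose one-electron oxidation by the excited iridium photocatalyst, loss of the benzoxazoline C2 proton to quinuclidine and β-scission of the C4–O bond release the planar C4 radical of the middle unit, while zerovalent nickel inserts into the C8–Br bond of 7, the divalent aryl-nickel species traps the radical, the trivalent complex reductively eliminates the C4–C8 bond and the reduced photocatalyst returns nickel to the zerovalent state. The closest known reaction types are the nickel/photoredox deoxygenative arylation of secondary alcohols through benzoxazolium adducts and the nickel-catalysed reductive arylation of secondary benzylic electrophiles, neither demonstrated at a flavan C4 or with a di-ortho-oxygenated aryl bromide. No ring is closed. The one new stereocentre, C4 of the middle unit, is under substrate control: the axial C3 gallate and the cis C2 aryl group cover the α face, so nickel should bind and deliver the aryl group on the β face (3,4-trans), and since radical capture at nickel is expected to be reversible the less crowded β-bound complex should be the one that eliminates. Regioselectivity (C8, not C6) is fixed by the bromine position; chemoselectivity follows because 13 has no halide and 7 no hydroxyl, so neither partner nor 15 can chain on; and a 1,2-acyloxy shift of the β-gallate is uphill from a benzylic radical. The near-neutral medium and a photocatalyst too weakly oxidising to attack alkoxyarenes should leave both gallate esters and all nineteen benzyl ethers intact.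

Step 11
Reactants: 15 perbenzylated trimer digallate
Product: 16 target, epicatechin-(4β→8)-epicatechin 3-O-gallate-(4β→8)-epicatechin 3-O-gallate
Conditions: H2 (1 atm), Pd(OH)2/C, THF/MeOH/H2O, rt; filtration, lyophilisation
Reagents that add atoms: none
Why: Heterogeneous hydrogenolysis, a standard end-game for benzylated procyanidin gallates, should cleave the eighteen aryl benzyl ethers and the one alkyl benzyl ether under neutral conditions that leave the esters, the interflavan bonds and all eight stereocentres untouched.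

Compound list
1 | (−)-epicatechin (2R,3R) | Oc1cc(O)c2c(c1)O[C@H](c1ccc(O)c(O)c1)[C@H](O)C2 | starting material
2 | 5,7,3',4'-tetra-O-benzylepicatechin | c1c(OCc3ccccc3)cc(OCc3ccccc3)c2c1O[C@H](c1ccc(OCc3ccccc3)c(OCc3ccccc3)c1)[C@H](O)C2 | intermediate
3 | 3,5,7,3',4'-penta-O-benzylepicatechin | c1c(OCc3ccccc3)cc(OCc3ccccc3)c2c1O[C@H](c1ccc(OCc3ccccc3)c(OCc3ccccc3)c1)[C@H](OCc1ccccc1)C2 | intermediate
4 | 3,5,7,3',4'-penta-O-benzyl-4β-hydroxyepicatechin (top unit) | O[C@H]1c2c(OCc3ccccc3)cc(OCc3ccccc3)cc2O[C@H](c2ccc(OCc3ccccc3)c(OCc3ccccc3)c2)[C@@H]1OCc1ccccc1 | intermediate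
5 | 8-bromo-5,7,3',4'-tetra-O-benzylepicatechin | Brc1c(OCc3ccccc3)cc(OCc3ccccc3)c2c1O[C@H](c1ccc(OCc3ccccc3)c(OCc3ccccc3)c1)[C@H](O)C2 | intermediate
6 | 3,4,5-tris(benzyloxy)benzoic acid | OC(=O)c1cc(OCc2ccccc2)c(OCc2ccccc2)c(OCc2ccccc2)c1 | starting material
7 | 8-bromo-5,7,3',4'-tetra-O-benzylepicatechin 3-O-(3,4,5-tri-O-benzylgallate) (bottom unit) | Brc1c(OCc3ccccc3)cc(OCc3ccccc3)c2c1O[C@H](c1ccc(OCc3ccccc3)c(OCc3ccccc3)c1)[C@H](OC(=O)c1cc(OCc3ccccc3)c(OCc3ccccc3)c(OCc3ccccc3)c1)C2 | intermediate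
8 | 8-bromo-5,7,3',4'-tetra-O-benzyl-4β-hydroxyepicatechin 3-O-(3,4,5-tri-O-benzylgallate) | O=C(O[C@@H]1[C@@H](O)c2c(OCc3ccccc3)cc(OCc3ccccc3)c(Br)c2O[C@@H]1c1ccc(OCc3ccccc3)c(OCc3ccccc3)c1)c1cc(OCc3ccccc3)c(OCc3ccccc3)c(OCc3ccccc3)c1 | intermediate
9 | 8-bromo-5,7,3',4'-tetra-O-benzyl-4β-(tert-butyldimethylsilyloxy)epicatechin 3-O-(3,4,5-tri-O-benzylgallate) (middle unit) | O=C(O[C@@H]1[C@@H](O[Si](C)(C)C(C)(C)C)c2c(OCc3ccccc3)cc(OCc3ccccc3)c(Br)c2O[C@@H]1c1ccc(OCc3ccccc3)c(OCc3ccccc3)c1)c1cc(OCc3ccccc3)c(OCc3ccccc3)c(OCc3ccccc3)c1 | intermediate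
10 | 5,7-di-tert-butyl-3-phenylbenzoxazolium tetrafluoroborate (alcohol activator) | CC(C)(C)c1cc(C(C)(C)C)c2oc[n+](-c3ccccc3)c2c1.F[B-](F)(F)F | starting material
11 | 2-[(3,5,7,3',4'-penta-O-benzylepicatechin-4β-yl)oxy]-5,7-di-tert-butyl-3-phenyl-2,3-dihydrobenzoxazole (epimers at benzoxazoline C2; not isolated) | CC(C)(C)c1cc(C(C)(C)C)c2OC(O[C@H]3c4c(OCc5ccccc5)cc(OCc5ccccc5)cc4O[C@H](c4ccc(OCc5ccccc5)c(OCc5ccccc5)c4)[C@@H]3OCc3ccccc3)N(c3ccccc3)c2c1 | intermediate
12 | penta-O-benzylepicatechin-(4β→8)-[tetra-O-benzyl-4β-(tert-butyldimethylsilyloxy)epicatechin 3-O-(tri-O-benzylgallate)] | O=C(O[C@@H]1[C@@H](O[Si](C)(C)C(C)(C)C)c2c(OCc3ccccc3)cc(OCc3ccccc3)c([C@H]3c4c(OCc5ccccc5)cc(OCc5ccccc5)cc4O[C@H](c4ccc(OCc5ccccc5)c(OCc5ccccc5)c4)[C@@H]3OCc3ccccc3)c2O[C@@H]1c1ccc(OCc3ccccc3)c(OCc3ccccc3)c1)c1cc(OCc3ccccc3)c(OCc3ccccc3)c(OCc3ccccc3)c1 | intermediate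
13 | penta-O-benzylepicatechin-(4β→8)-[tetra-O-benzyl-4β-hydroxyepicatechin 3-O-(tri-O-benzylgallate)] | O=C(O[C@@H]1[C@@H](O)c2c(OCc3ccccc3)cc(OCc3ccccc3)c([C@H]3c4c(OCc5ccccc5)cc(OCc5ccccc5)cc4O[C@H](c4ccc(OCc5ccccc5)c(OCc5ccccc5)c4)[C@@H]3OCc3ccccc3)c2O[C@@H]1c1ccc(OCc3ccccc3)c(OCc3ccccc3)c1)c1cc(OCc3ccccc3)c(OCc3ccccc3)c(OCc3ccccc3)c1 | intermediate
14 | 2-alkoxy-5,7-di-tert-butyl-3-phenyl-2,3-dihydrobenzoxazole derived from the middle-unit 4β-oxygen of 13 (epimers at benzoxazoline C2; not isolated) | O=C(O[C@@H]1[C@@H](OC6Oc7c(C(C)(C)C)cc(C(C)(C)C)cc7N6c6ccccc6)c2c(OCc3ccccc3)cc(OCc3ccccc3)c([C@H]3c4c(OCc5ccccc5)cc(OCc5ccccc5)cc4O[C@H](c4ccc(OCc5ccccc5)c(OCc5ccccc5)c4)[C@@H]3OCc3ccccc3)c2O[C@@H]1c1ccc(OCc3ccccc3)c(OCc3ccccc3)c1)c1cc(OCc3ccccc3)c(OCc3ccccc3)c(OCc3ccccc3)c1 | intermediate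
15 | nonadeca-O-benzyl epicatechin-(4β→8)-epicatechin 3-O-gallate-(4β→8)-epicatechin 3-O-gallate | O=C(O[C@@H]1[C@@H](c2c(OCc4ccccc4)cc(OCc4ccccc4)c3c2O[C@H](c2ccc(OCc4ccccc4)c(OCc4ccccc4)c2)[C@H](OC(=O)c2cc(OCc4ccccc4)c(OCc4ccccc4)c(OCc4ccccc4)c2)C3)c2c(OCc3ccccc3)cc(OCc3ccccc3)c([C@H]3c4c(OCc5ccccc5)cc(OCc5ccccc5)cc4O[C@H](c4ccc(OCc5ccccc5)c(OCc5ccccc5)c4)[C@@H]3OCc3ccccc3)c2O[C@@H]1c1ccc(OCc3ccccc3)c(OCc3ccccc3)c1)c1cc(OCc3ccccc3)c(OCc3ccccc3)c(OCc3ccccc3)c1 | intermediate
16 | CNP0279403.1, epicatechin-(4β→8)-epicatechin 3-O-gallate-(4β→8)-epicatechin 3-O-gallate | O=C(O[C@@H]1[C@@H](c2c(O)cc(O)c3c2O[C@H](c2ccc(O)c(O)c2)[C@H](OC(=O)c2cc(O)c(O)c(O)c2)C3)c2c(O)cc(O)c([C@H]3c4c(O)cc(O)cc4O[C@H](c4ccc(O)c(O)c4)[C@@H]3O)c2O[C@@H]1c1ccc(O)c(O)c1)c1cc(O)c(O)c(O)c1 | target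

Total step count: 11. Longest linear sequence: 9 steps (1 → 2 → 5 → 7 → 8 → 9 → 12 → 13 → 15 → 16).

Steps most likely to fail

1. Step 10.
- **Risk:** Insertion of nickel into the crowded, electron-rich C8–Br bond and capture of the bulky dimer radical may both be slow. Radical dimerisation, hydrogen abstraction at C4 or loss of bromine could then outrun bond formation, and facial selectivity could erode.
- **Fallback:** The bond is formed by a polar rather than a radical route, using the known acid-promoted condensation of a flavan-4-ol with a flavan-3-ol. It sets out from 13 and 2. Catalytic TMSOTf in CH2Cl2 at −78 °C should ionise the C4 carbinol of 13. A four- to fivefold excess of 2, which outcompetes the free C8 of the top unit of 13, should attack through its C8 on the β face. This should give the perbenzylated trimer monogallate with a free 3-OH on the bottom unit F1. Steglich esterification of F1 with 6 (DCC, DMAP, CH2Cl2) comes back to the route at 15.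

2. Step 8.
- **Risk:** The same slow oxidative addition and slow radical capture apply, and the C4 silyl ether next to the reacting ring may be lost under prolonged irradiation.
- **Fallback:** This is a Friedel–Crafts union followed by late oxidation. It sets out from 4 and 2. Catalytic TMSOTf (CH2Cl2, −78 °C) with excess 2 should give the perbenzylated epicatechin-(4β→8)-epicatechin dimer with a free 3-OH on the lower unit F2. Steglich esterification with 6 should give its lower-unit 3-O-(tri-O-benzylgallate) F3. DDQ in CH2Cl2/H2O should then oxidise the only C4 methylene. The remaining C4–H of the upper unit is pseudo-equatorial, poorly aligned with its ring A and buried between two rings. The fallback comes back at 13 and so bypasses 12 and step 9.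

3. Step 6.
- **Risk:** Hydride abstraction from a ring A deactivated by bromine, next to an electron-withdrawing acyloxy group, may be sluggish. Over-oxidation of the carbinol or attack on benzyl ethers could then compete.
- **Fallback:** The C–H oxidation is moved ahead of the halogenation. It sets out from 2 and 6. Steglich esterification should give 5,7,3',4'-tetra-O-benzylepicatechin 3-O-(tri-O-benzylgallate) F4. DDQ in CH2Cl2/H2O on this more electron-rich ring A should give its 4β-carbinol F5. TBSCl/imidazole should give the 4β-silyl ether F6. NBS (1 equiv, CH2Cl2, −78 °C), known to select C8 in 4-oxygenated benzylated flavans, comes back to the route at 9.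

Further compounds
F1 | step 10 | perbenzylated epicatechin-(4β→8)-epicatechin 3-O-gallate-(4β→8)-epicatechin with free bottom 3-OH | O=C(O[C@@H]1[C@@H](c2c(OCc4ccccc4)cc(OCc4ccccc4)c3c2O[C@H](c2ccc(OCc4ccccc4)c(OCc4ccccc4)c2)[C@H](O)C3)c2c(OCc3ccccc3)cc(OCc3ccccc3)c([C@H]3c4c(OCc5ccccc5)cc(OCc5ccccc5)cc4O[C@H](c4ccc(OCc5ccccc5)c(OCc5ccccc5)c4)[C@@H]3OCc3ccccc3)c2O[C@@H]1c1ccc(OCc3ccccc3)c(OCc3ccccc3)c1)c1cc(OCc3ccccc3)c(OCc3ccccc3)c(OCc3ccccc3)c1
F2 | step 8 | penta-O-benzylepicatechin-(4β→8)-tetra-O-benzylepicatechin with free lower 3-OH | O[C@@H]1Cc2c(OCc3ccccc3)cc(OCc3ccccc3)c([C@H]3c4c(OCc5ccccc5)cc(OCc5ccccc5)cc4O[C@H](c4ccc(OCc5ccccc5)c(OCc5ccccc5)c4)[C@@H]3OCc3ccccc3)c2O[C@@H]1c1ccc(OCc3ccccc3)c(OCc3ccccc3)c1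
F3 | step 8 | penta-O-benzylepicatechin-(4β→8)-[tetra-O-benzylepicatechin 3-O-(tri-O-benzylgallate)], lower C4 methylene | O=C(O[C@@H]1Cc2c(OCc3ccccc3)cc(OCc3ccccc3)c([C@H]3c4c(OCc5ccccc5)cc(OCc5ccccc5)cc4O[C@H](c4ccc(OCc5ccccc5)c(OCc5ccccc5)c4)[C@@H]3OCc3ccccc3)c2O[C@@H]1c1ccc(OCc3ccccc3)c(OCc3ccccc3)c1)c1cc(OCc3ccccc3)c(OCc3ccccc3)c(OCc3ccccc3)c1
F4 | step 6 | 5,7,3',4'-tetra-O-benzylepicatechin 3-O-(tri-O-benzylgallate) | c1c(OCc3ccccc3)cc(OCc3ccccc3)c2c1O[C@H](c1ccc(OCc3ccccc3)c(OCc3ccccc3)c1)[C@H](OC(=O)c1cc(OCc3ccccc3)c(OCc3ccccc3)c(OCc3ccccc3)c1)C2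
F5 | step 6 | 5,7,3',4'-tetra-O-benzyl-4β-hydroxyepicatechin 3-O-(tri-O-benzylgallate) | O=C(O[C@@H]1[C@@H](O)c2c(OCc3ccccc3)cc(OCc3ccccc3)cc2O[C@@H]1c1ccc(OCc3ccccc3)c(OCc3ccccc3)c1)c1cc(OCc3ccccc3)c(OCc3ccccc3)c(OCc3ccccc3)c1
F6 | step 6 | 5,7,3',4'-tetra-O-benzyl-4β-(tert-butyldimethylsilyloxy)epicatechin 3-O-(tri-O-benzylgallate) | O=C(O[C@@H]1[C@@H](O[Si](C)(C)C(C)(C)C)c2c(OCc3ccccc3)cc(OCc3ccccc3)cc2O[C@@H]1c1ccc(OCc3ccccc3)c(OCc3ccccc3)c1)c1cc(OCc3ccccc3)c(OCc3ccccc3)c(OCc3ccccc3)c1
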